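**Plan**

Retrosynthesis: the 3-O-methyl bond is cut first, then the C3–C4 bond of the pyranone ring, then the O1–C2 aryl ether bond, and last the 4'-O-prenyl and 7-O-methyl bonds, leading back to 2,4,6-trihydroxybenzaldehyde, methyl 4-hydroxymandelate and prenyl bromide.
Enabling feature: in the chromen-4-one ring, C4 (the ketone) and C3 (the oxygen-bearing enol carbon, one half of a masked 1,2-dione) are neighbours that both sit at carbonyl oxidation level, so joining them needs polarity reversal at C4; C2 carries the aryl group and one hydrogen, whose loss aromatises the ring after closure.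
Forward: the A-ring aldehyde (4-O-methylation) and the B-ring mandelate (O-prenylation) are made separately and joined through O1–C2 by Mitsunobu etherification.
The only ring formed, the pyranone, is then closed by carbene-catalysed acylation of the umpoled formyl carbon by the tethered ester (C3–C4), and selective 3-O-methylation completes the target.
Stereochemistry: the target has no stereocentre and no stereogenic double bond; the single sp3 centre carried through (the mandelate carbon, racemic) is erased in the ring closure.

Key step: step 4

Assumption: since the target SMILES holds no stereocentre and no stereogenic alkene, the compound is achiral and "single enantiomer" sets no stereochemical task; the mandelate-derived carbon is used racemic.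

**Route**

Step 1
Reactants: 1 2,4,6-trihydroxybenzaldehyde
Product: 2 2,6-dihydroxy-4-methoxybenzaldehyde
Conditions: Me2SO4 (1.0 equiv), K2CO3 (1.0 equiv), acetone, 0 °C → rt
Reagents that add atoms: dimethyl sulfate, COS(=O)(=O)OC
Why: Regioselective Williamson O-methylation, in which the 4-hydroxyl (para to the formyl group, not hydrogen-bonded, most acidic) is the one ionised by a single equivalent of carbonate while the two ortho hydroxyls stay chelated to the carbonyl.

Step 2
Reactants: 3 methyl 2-hydroxy-2-(4-hydroxyphenyl)acetate (methyl 4-hydroxymandelate, racemic); 4 1-bromo-3-methylbut-2-ene (prenyl bromide)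
Product: 5 methyl 2-hydroxy-2-{4-[(3-methylbut-2-en-1-yl)oxy]phenyl}acetate (racemic)
Conditions: K2CO3 (1.5 equiv), acetone, reflux
Reagents that add atoms: none
Why: Williamson etherification in which carbonate ionises only the phenol, far more acidic than the secondary α-hydroxy ester alcohol, and the phenoxide displaces the primary allylic bromide by SN2.

Step 3
Reactants: 2 2,6-dihydroxy-4-methoxybenzaldehyde; 5 methyl 2-hydroxy-2-{4-[(3-methylbut-2-en-1-yl)oxy]phenyl}acetate
Product: 6 methyl 2-(2-formyl-3-hydroxy-5-methoxyphenoxy)-2-{4-[(3-methylbut-2-en-1-yl)oxy]phenyl}acetate (racemic)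
Conditions: PPh3 (1.3 equiv), DIAD (1.3 equiv), THF, 0 °C → rt; 2 in 1.2-fold excess
Reagents that add atoms: none
Why: Mitsunobu etherification of a mandelate carbinol by an acidic salicylaldehyde-type phenol, where the two hydroxyls of 2 are equivalent and the one left after the first etherification is more tightly chelated and more hindered, so the reaction should stop at the mono-ether; the new centre forms racemic and is erased in step 4.

Step 4
Reactants: 6 methyl 2-(2-formyl-3-hydroxy-5-methoxyphenoxy)-2-{4-[(3-methylbut-2-en-1-yl)oxy]phenyl}acetate
Product: 8 3,5-dihydroxy-7-methoxy-2-{4-[(3-methylbut-2-en-1-yl)oxy]phenyl}-4H-chromen-4-one, via chromane-3,4-dione 7 (not isolated)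
Conditions: 2-mesityl-6,7-dihydro-5H-pyrrolo[2,1-c][1,2,4]triazol-2-ium chloride (20 mol %), DBU (20 mol %), 4 Å MS, degassed 1,4-dioxane, 80 °C, Ar
Reagents that add atoms: none
Why: Proposed new method: the carbene adds to the formyl group of 6 and proton transfer gives the hydroxy-enamine acyl-anion equivalent, whose carbon (C4) attacks the ester carbonyl (C3, made more electrophilic by its α-aryloxy group); the tetrahedral adduct then expels methoxide and the carbene to give dione 7, whose doubly activated C2–H enolises at once to the aromatic 3-hydroxy-4-pyranone 8. The closest known reaction types are the carbene-catalysed intramolecular crossed benzoin of salicylaldehyde-tethered ketones to 3-hydroxychroman-4-ones and the analogous aldehyde–nitrile cyclisation to 3-aminochromones; an unactivated ester as acceptor is the new element. The pyranone ring closes in a 6-exo-trig mode and no stereocentre is created, the racemic C2 centre of 6 being lost on enolisation. The selectivity needed is acyl-anion acylation over the base-induced aldol of the ester enolate onto the aldehyde, and it is secured because that aldol adduct, a 2,2-disubstituted 3-hydroxy-2,3-dihydrobenzofuran, cannot dehydrate at its quaternary carbon and reverts, whereas aromatisation of 7 is irreversible. Homo-benzoin dimerisation is held back by the two ortho oxygens flanking the formyl group, and the methoxide set free is taken up by the acidic 3-hydroxyl of 8, so the base stays catalytic and most of 6 keeps its ortho hydroxyl hydrogen-bonded to, and polarising, the formyl oxygen.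

Step 5
Reactants: 8 3,5-dihydroxy-7-methoxy-2-{4-[(3-methylbut-2-en-1-yl)oxy]phenyl}-4H-chromen-4-one
Product: 9 5-hydroxy-3,7-dimethoxy-2-{4-[(3-methylbut-2-en-1-yl)oxy]phenyl}-4H-chromen-4-one
Conditions: Me2SO4 (1.1 equiv), K2CO3 (1.5 equiv), acetone, reflux
Reagents that add atoms: dimethyl sulfate, COS(=O)(=O)OC
Why: Selective Williamson O-methylation of a flavonol, in which the enolic 3-hydroxyl is more acidic and accessible than the 5-hydroxyl, which is locked in a strong hydrogen bond to the C4 carbonyl and resists methylation under carbonate conditions.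

**Compound list**

1 | 2,4,6-trihydroxybenzaldehyde | O=Cc1c(O)cc(O)cc1O | starting material
2 | 2,6-dihydroxy-4-methoxybenzaldehyde | COc1cc(O)c(C=O)c(O)c1 | intermediate
3 | methyl 2-hydroxy-2-(4-hydroxyphenyl)acetate (methyl 4-hydroxymandelate, racemic) | COC(=O)C(O)c1ccc(O)cc1 | starting material
4 | 1-bromo-3-methylbut-2-ene (prenyl bromide) | CC(C)=CCBr | starting material
5 | methyl 2-hydroxy-2-{4-[(3-methylbut-2-en-1-yl)oxy]phenyl}acetate (racemic) | COC(=O)C(O)c1ccc(OCC=C(C)C)cc1 | intermediate
6 | methyl 2-(2-formyl-3-hydroxy-5-methoxyphenoxy)-2-{4-[(3-methylbut-2-en-1-yl)oxy]phenyl}acetate (racemic) | COC(=O)C(Oc1cc(OC)cc(O)c1C=O)c1ccc(OCC=C(C)C)cc1 | intermediate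
7 | 5-hydroxy-7-methoxy-2-{4-[(3-methylbut-2-en-1-yl)oxy]phenyl}chromane-3,4-dione (racemic, not isolated) | COc1cc(O)c2c(c1)OC(c1ccc(OCC=C(C)C)cc1)C(=O)C2=O | intermediate
8 | 3,5-dihydroxy-7-methoxy-2-{4-[(3-methylbut-2-en-1-yl)oxy]phenyl}-4H-chromen-4-one | COc1cc(O)c2c(=O)c(O)c(-c3ccc(OCC=C(C)C)cc3)oc2c1 | intermediate
9 | 5-hydroxy-3,7-dimethoxy-2-{4-[(3-methylbut-2-en-1-yl)oxy]phenyl}-4H-chromen-4-one | COc1cc(O)c2c(=O)c(OC)c(-c3ccc(OCC=C(C)C)cc3)oc2c1 | target

**Step count**

Total steps: 5. Longest linear sequence: 4 steps (1 → 2 → 6 → 8 → 9; the branch 3 → 5 → 6 → 8 → 9 is equally long).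

**Steps most likely to fail**

1. Step 4 (carbene-catalysed ring closure). Carbene addition to a formyl group flanked by two ortho oxygens and deactivated by three donor substituents may be slow. The hydroxy-enamine, once formed, may also add to a plain methyl ester too slowly to outrun catalyst decay and reversible enolate chemistry, so that conversion stalls. The fallback uses only known reactions, gives up the C3–C4 disconnection, sets out from prenyl bromide 4 and comes back to the route at flavonol 8. Compound 4 alkylates commercial 4-hydroxybenzaldehyde (K2CO3, acetone, reflux) to give 4-[(3-methylbut-2-en-1-yl)oxy]benzaldehyde F1. Commercial 2',6'-dihydroxy-4'-methoxyacetophenone is mono-protected (MOMCl, i-Pr2NEt, CH2Cl2, 0 °C) to 1-[2-hydroxy-4-methoxy-6-(methoxymethoxy)phenyl]ethan-1-one F2. Claisen–Schmidt condensation of F2 with F1 (KOH, EtOH, rt) should give the 2'-hydroxychalcone (E)-1-[2-hydroxy-4-methoxy-6-(methoxymethoxy)phenyl]-3-{4-[(3-methylbut-2-en-1-yl)oxy]phenyl}prop-2-en-1-one F3. Algar–Flynn–Oyamada oxidation (30% H2O2, aq. NaOH, MeOH, 0 °C → rt) should close the pyranone to 3-hydroxy-7-methoxy-5-(methoxymethoxy)-2-{4-[(3-methylbut-2-en-1-yl)oxy]phenyl}-4H-chromen-4-one F4; the electron-rich prenyl alkene is inert to the nucleophilic peroxide. Mild acid (dilute HCl, MeOH, rt) then removes the labile peri acetal and returns 8, which enters step 5.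

2. Step 3 (Mitsunobu etherification). The remaining phenol may be etherified a second time. Alternatively, the electron-rich benzylic oxyphosphonium may ionise and be captured by the hydrazide faster than by the hindered, chelated phenol. The fallback replaces redox condensation by phenoxide SN2, sets out from 5 and comes back at 6. Appel bromination of 5 (CBr4, PPh3, CH2Cl2, 0 °C) should give methyl 2-bromo-2-{4-[(3-methylbut-2-en-1-yl)oxy]phenyl}acetate F5, used crude. Alkylation of 2 (1.2 equiv) with F5 (K2CO3 1.0 equiv, acetone, rt) should then give 6.

3. Step 1 (mono-methylation). Over-alkylation of the chelated hydroxyls, or C-methylation of the phloroglucinol nucleus, may erode mono-selectivity and give mixtures that are hard to separate. The fallback moves the source of selectivity from kinetic acidity to chelation-controlled dealkylation, sets out from 1 and comes back at 2. Exhaustive methylation of 1 (excess Me2SO4, K2CO3, acetone, reflux) gives 2,4,6-trimethoxybenzaldehyde F6. Aluminium chloride (excess, CH2Cl2, rt → reflux) should then cleave only the two methyl ethers ortho to the coordinating formyl group, leaving the para methoxy group and returning 2.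

**Further compounds**

F1 | step 4 | 4-[(3-methylbut-2-en-1-yl)oxy]benzaldehyde | CC(C)=CCOc1ccc(C=O)cc1
F2 | step 4 | 1-[2-hydroxy-4-methoxy-6-(methoxymethoxy)phenyl]ethan-1-one | CC(=O)c1c(O)cc(OC)cc1OCOC
F3 | step 4 | (E)-1-[2-hydroxy-4-methoxy-6-(methoxymethoxy)phenyl]-3-{4-[(3-methylbut-2-en-1-yl)oxy]phenyl}prop-2-en-1-one | COCOc1cc(OC)cc(O)c1C(=O)/C=C/c1ccc(OCC=C(C)C)cc1
F4 | step 4 | 3-hydroxy-7-methoxy-5-(methoxymethoxy)-2-{4-[(3-methylbut-2-en-1-yl)oxy]phenyl}-4H-chromen-4-one | COCOc1cc(OC)cc2oc(-c3ccc(OCC=C(C)C)cc3)c(O)c(=O)c12
F5 | step 3 | methyl 2-bromo-2-{4-[(3-methylbut-2-en-1-yl)oxy]phenyl}acetate (racemic) | COC(=O)C(Br)c1ccc(OCC=C(C)C)cc1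
F6 | step 1 | 2,4,6-trimethoxybenzaldehyde | COc1cc(OC)c(C=O)c(OC)c1
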